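All runs were computed with constants of no real substance, and the scatter is random.

Late in both runs the complex with one exchanged stays near 32.6 % while the complex with two exchanged still creeps upward, so the second exchange looks like a slow leak from a nearly steady pool.

| flask | starting complex | incoming ligand | remark | time |
|---|---|---|---|---|
| green | 0.34 M | 0.50 equiv | run made earlier |  |
| blue | 0.75 M | 0.50 equiv | run made earlier |  |
| flask | 0.50 M | 0.500 equiv |  | 6.0 min |

| run | time / min | complex with two exchanged / % | complex with one exchanged / % |
|---|---|---|---|
| green | 0.333 | 0 | 14.3 |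
| green | 0.833 | 0 | 23.9 |
| green | 1.50 | 0 | 29.1 |
| green | 2.50 | 0.4 | 31.2 |
| green | 4.00 | 1.5 | 31.1 |
| blue | 0.333 | 0 | 23.7 |
| blue | 0.833 | 0.5 | 32.5 |
| blue | 1.50 | 0.7 | 33.3 |
| blue | 2.50 | 1.5 | 32.6 |
| blue | 4.00 | 1.5 | 31.0 |

(standard deviation of a reading: 0.5 percentage points)

- equivalents of incoming ligand to starting complex, everything else as given, that leave most complex with two exchanged at 6.0 min
- the amount of complex with two exchanged then, in percent of the starting complex charged
- the amount of complex with two exchanged with the amounts as given



The blue run offers a stretch to read: from 0.833 min to 4.00 min it gains 1 percentage point, but that is just twice the scatter. My own reckoning starts from dc(two exchanged)/dt = k c(one exchanged) c(incoming ligand). If both factors stay flat, the rate is constant, so the step is pseudo-zero-order and integrates to a straight line. The ligand not taken up in blue is about 0.131 M, so the reading gives 0.0742 M⁻¹ min⁻¹, the feed constant. In this flask the same count leaves 0.0870 M, so the time constant is 155 min and the line reaches 1.26 % at 6.0 min. A line has no peak, so it offers no best equivalents.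

The forecast gives 1.8 %, and a best of 14 % at 3 equiv, saying “this is very uncertain”.

The flask gives 1.20 %, and a best of 13.0 % at 6.03 equiv, twice the forecast's equivalents.

    complex with two exchanged + incoming ligand ⇌ leaving ligand + complex with three exchanged (K = 1.77, k = 0.110 M⁻¹ s⁻¹)
    complex with three exchanged + incoming ligand ⇌ leaving ligand + complex with four exchanged (K = 1.60, k = 0.0717 M⁻¹ s⁻¹)
    starting complex + incoming ligand ⇌ leaving ligand + complex with one exchanged (K = 1.84, k = 0.0578 M⁻¹ s⁻¹)
    incoming ligand ⇌ dormant form (K = 0.740, k = 0.00518 s⁻¹)
    complex with one exchanged + incoming ligand ⇌ leaving ligand + complex with two exchanged (K = 2.62, k = 0.00308 M⁻¹ s⁻¹)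

This flask is not at rest at 6.0 min. By 60.0 min the complex with two exchanged reaches 5.68 %, the complex with one exchanged falls from 30.9 % to 21.2 %, and the starting complex rises from 67.4 % to 71.1 %. The feed-constant line gives 12.6 % there, more than the flask, and the pool in the flask is no longer flat.

In a neighbour flask with 2.00 equiv of incoming ligand, free and dormant ligand total 0.500 M at 6.00 min, so the line with 0.0742 M⁻¹ min⁻¹ gives 9.10 %. The computed value is 7.36 %.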